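**Retrosynthetic overview**
1. The only stereocenter, C2 (S), and both benzopyranone ring systems are bought: (2S)-hesperetin 1 (carried as its 7-O-benzyl ether 2) for the flavanone half and apigenin 7,4'-dimethyl ether 3 for the flavone half.
2. Key disconnection: the tetra-ortho-substituted C2'–C6'' biaryl bond is cut back to two C–H bonds held together by an O3'–Si(iPr)2–O5'' bridge (silyl triflate 4, silaketal 5) and joined by anodic dehydrogenative coupling.
3. Ring order: no ring of the target is built. The only ring formed is the temporary seven-membered dibenzodioxasilepine 6, opened by fluoride in the same pot to biaryl 7.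
4. Last disconnection: three O-methyl groups and one O-benzyl group, removed together with BBr3 to give target 8.

Assumption and locants: the target SMILES gives no descriptor for the hindered C2'–C6'' axis, so only C2 (S) is controlled, and (2S)-hesperetin (aglycone of citrus hesperidin) is taken as bought enantiopure; unprimed locants = flavanone rings A/C, ' = its ring B, '' = flavone rings A/C, ''' = flavone ring B.

**Step 1**
Reactants: 1 (2S)-hesperetin [(2S)-5,7-dihydroxy-2-(3-hydroxy-4-methoxyphenyl)chroman-4-one]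
Product: 2 (2S)-7-(benzyloxy)-5-hydroxy-2-(3-hydroxy-4-methoxyphenyl)chroman-4-one
Conditions: BnOH (1.05 equiv), PPh3 (1.2 equiv), DIAD (1.2 equiv), THF, 0 °C → rt
Reagents that add atoms: benzyl alcohol, OCc1ccccc1
Why: Mitsunobu etherification, in which the betaine deprotonates only the most acidic phenol (7-OH, para to the C4 carbonyl; 3'-OH is about two pKa units weaker and 5-OH is locked in a hydrogen bond), while the neutral medium avoids the base-induced retro-oxa-Michael opening that would racemise C2, so the bought (2S) centre is carried through unchanged.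

**Step 2**
Reactants: 3 apigenin 7,4'-dimethyl ether [5-hydroxy-7-methoxy-2-(4-methoxyphenyl)-4H-chromen-4-one]; 2 (2S)-7-(benzyloxy)-5-hydroxy-2-(3-hydroxy-4-methoxyphenyl)chroman-4-one
Product: 5 (2S)-7-(benzyloxy)-5-hydroxy-2-{3-[({[7-methoxy-2-(4-methoxyphenyl)-4-oxo-4H-chromen-5-yl]oxy}diisopropylsilyl)oxy]-4-methoxyphenyl}chroman-4-one, via silyl triflate 4 (not isolated)
Conditions: 3 (1.1 equiv), iPr2Si(OTf)2 (1.0 equiv), 2,6-lutidine (3 equiv), CH2Cl2, 0 °C → rt; then 2 (0.9 equiv), −40 → 0 °C; quick filtration through neutral Al2O3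
Reagents that add atoms: diisopropylsilyl bis(trifluoromethanesulfonate), CC(C)[Si](OS(=O)(=O)C(F)(F)F)(OS(=O)(=O)C(F)(F)F)C(C)C
Why: Stepwise silyl ether formation through a silyl triflate (mixed silaketal, temporary silicon tether): the bis-triflate silylates the chelated 5-OH of 3 (its only OH) and stops at the hindered, carbonyl-chelated mono-triflate, which is then taken by the only free, non-chelated phenol of 2 (3'-OH; 7-O is benzylated, 5-OH chelated), and the non-nucleophilic base leaves C2 untouched.

**Step 3**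
Reactants: 5 the O3'–Si(iPr)2–O5'' silaketal
Product: 7 (2S)-7-(benzyloxy)-5-hydroxy-2-{3-hydroxy-2-[5-hydroxy-7-methoxy-2-(4-methoxyphenyl)-4-oxo-4H-chromen-6-yl]-4-methoxyphenyl}chroman-4-one, via dibenzodioxasilepine 6 (not isolated)
Conditions: undivided cell, BDD anode, Pt cathode, constant current 2.5 mA cm−2, 2.2 F mol−1, 5 mM in HFIP/CH2Cl2 (4:1), Bu3MeN+ MeOSO3− (0.1 M), 10 °C; then evaporate, 48% aq. HF, MeCN, 0 °C → rt
Reagents that add atoms: none
Why: Proposed new method: anodic oxidation in HFIP (which stabilises aryl radical cations and shields products from over-oxidation) should take one electron from the most electron-rich ring, the 3'-silyloxy-4'-methoxyphenyl ring B, and the O3'–Si–O5'' bridge then lets the silyloxy/methoxy-activated C6'' attack C2' through a seven-membered transition state, the only closure available because the other ortho carbons of the two bridging oxygens (C4' and C4a'') carry no hydrogen, after which a second electron transfer and loss of two protons (reduced to H2 at the cathode) give the dibenzo[d,f][1,3,2]dioxasilepine that HF opens to the free 2,2'-biphenol; the closest known reaction types are the anodic dehydrogenative cross-coupling of phenols and O-silyl phenols in HFIP at BDD and the trivalent-iodine-mediated oxidative biaryl coupling of silaketal-tethered aryl ethers, neither shown as an electrolysis across a silicon bridge or on flavonoids; no stereocenter is formed and C2 (S) is a spectator.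

**Step 4**
Reactants: 7 the 7-O-benzyl 4',7'',4'''-tri-O-methyl biaryl
Product: 8 (2S)-2-{2-[5,7-dihydroxy-2-(4-hydroxyphenyl)-4-oxo-4H-chromen-6-yl]-3,4-dihydroxyphenyl}-5,7-dihydroxychroman-4-one (target)
Conditions: BBr3 (15 equiv), CH2Cl2, −78 °C → rt, 16–24 h; H2O quench at 0 °C; C18 chromatography (H2O/MeCN, 0.1% HCO2H), no base, degassed solvents
Reagents that add atoms: none
Why: Lewis-acid ether cleavage (BBr3 dealkylation): the benzyl ether and the guaiacol-type 4'-methyl ether go below 0 °C and the two flavone methyl ethers at room temperature, while boron chelation of each 5-O/4-C=O unit and the absence of base keep the C2–O1 bond closed so the (2S) centre is retained, and the flavone C2''=C3'' bond is inert.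

**Compound list**
1 | (2S)-hesperetin, (2S)-5,7-dihydroxy-2-(3-hydroxy-4-methoxyphenyl)chroman-4-one | O=C1C[C@@H](c2ccc(OC)c(O)c2)Oc2cc(O)cc(O)c21 | starting material
2 | (2S)-7-(benzyloxy)-5-hydroxy-2-(3-hydroxy-4-methoxyphenyl)chroman-4-one | O=C1C[C@@H](c2ccc(OC)c(O)c2)Oc2cc(OCc3ccccc3)cc(O)c21 | intermediate
3 | apigenin 7,4'-dimethyl ether, 5-hydroxy-7-methoxy-2-(4-methoxyphenyl)-4H-chromen-4-one | O=c1cc(-c2ccc(OC)cc2)oc2cc(OC)cc(O)c12 | starting material
4 | silyl triflate: 5-O-[diisopropyl(trifluoromethanesulfonyloxy)silyl] ether of 3 | O=c1cc(-c2ccc(OC)cc2)oc2cc(OC)cc(O[Si](C(C)C)(C(C)C)OS(=O)(=O)C(F)(F)F)c12 | intermediate (not isolated)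
5 | mixed silaketal, Si(iPr)2 bridging O3' of 2 and O5'' of 3, (2S) | O=C1C[C@@H](c2ccc(OC)c(O[Si](C(C)C)(C(C)C)Oc3cc(OC)cc4oc(-c5ccc(OC)cc5)cc(=O)c34)c2)Oc2cc(OCc3ccccc3)cc(O)c21 | intermediate
6 | 2,2-diisopropyl-dibenzo[d,f][1,3,2]dioxasilepine: C2'–C6'' bond formed, Si still bridging O3' and O5'', (2S) | O=C1C[C@@H](c2ccc(OC)c3O[Si](C(C)C)(C(C)C)Oc4c(c(OC)cc5oc(-c6ccc(OC)cc6)cc(=O)c45)-c23)Oc2cc(OCc3ccccc3)cc(O)c21 | intermediate (not isolated)
7 | (2S)-7-(benzyloxy)-5-hydroxy-2-{3-hydroxy-2-[5-hydroxy-7-methoxy-2-(4-methoxyphenyl)-4-oxo-4H-chromen-6-yl]-4-methoxyphenyl}chroman-4-one | O=C1C[C@@H](c2ccc(OC)c(O)c2-c2c(OC)cc3oc(-c4ccc(OC)cc4)cc(=O)c3c2O)Oc2cc(OCc3ccccc3)cc(O)c21 | intermediate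
8 | (2S)-2-{2-[5,7-dihydroxy-2-(4-hydroxyphenyl)-4-oxo-4H-chromen-6-yl]-3,4-dihydroxyphenyl}-5,7-dihydroxychroman-4-one | O=C1C[C@@H](c2ccc(O)c(O)c2-c2c(O)cc3oc(-c4ccc(O)cc4)cc(=O)c3c2O)Oc2cc(O)cc(O)c21 | target

**Totals**
Total steps: 4. Longest linear sequence: 4 (1 → 2 → 5 → 7 → 8); 3 enters at step 2 as bought.

**Steps most likely to fail**

Step 3 (the new anodic coupling) is the most uncertain. The radical cation of ring B may instead lose the benzylic C2–H, which would aromatise the flavanone and destroy the stereocenter. The untethered ring A of the flavanone half may be oxidised unproductively, and the carbonyl-flanked O5''–Si bond may solvolyse in HFIP before closure. The fallback uses known chemistry, sets out from 5 and comes back at 7. It leaves electrolysis altogether and closes the biaryl by a reagent-bound two-electron oxidation with the trivalent iodine reagent PhI(OCOCF3)2 activated by BF3·OEt2 in CH2Cl2 at −40 °C. This is the established way of turning silicon-tethered bis(aryl ethers) into bridged biaryls, run aprotic and cold so that neither benzylic deprotonation nor Si–O solvolysis is favoured. It gives the same silepine 6, which aq. HF opens to 7; it makes no new compound (F0).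

Step 4 is the second risk. The long room-temperature exposure to BBr3 needed for the two flavone methyl ethers may ionise the C2–O1 bond once the 4'-oxygen is unmasked, causing ring opening or erosion at C2, and benzyl bromide may C-alkylate the phloroglucinol rings. The fallback changes the protecting-group plan so that no hard methyl ether reaches the end, at the cost of one more step; it sets out from 2 and comes back at 8.
- Apigenin F1 is dibenzylated at its two acidic hydroxyls (BnBr 2.2 equiv, K2CO3, DMF, rt) to 7,4'-di-O-benzylapigenin F2.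
- F2 is used in place of 3: iPr2Si(OTf)2/2,6-lutidine gives silyl triflate F3, and addition of 2 gives silaketal F4.
- Coupling as in step 3 gives silepine F5, and aq. HF gives the tri-O-benzyl mono-O-methyl biaryl F6.
- BBr3 at −78 → 0 °C for about 1 h then only has to cleave benzyl ethers and the guaiacol-type 4'-methyl ether (assisted by the neighbouring 3'-OH), giving 8.

Step 2 is the third risk. The chelated 5-OH of 3 may silylate sluggishly, the mono-triflate may react twice, and 5 may hydrolyse on isolation. The fallback sets out from 3 and comes back at 5. It activates the nucleophile instead of the electrophile: the sodium 5-phenoxide of achiral 3 (NaH, THF, 0 °C) is added to excess iPr2SiCl2 (5 equiv), and the excess silane is removed in vacuo to leave chlorosilane F7. F7 is then joined to the 3'-OH of 2 by ordinary chlorosilane chemistry (imidazole, DMAP cat., CH2Cl2, 0 °C → rt) to give 5, which is taken crude into the electrolysis.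

**Further compounds**
F0 | step 3 | none | none
F1 | step 4 | apigenin | O=c1cc(-c2ccc(O)cc2)oc2cc(O)cc(O)c12
F2 | step 4 | 7,4'-di-O-benzylapigenin, 7-(benzyloxy)-2-[4-(benzyloxy)phenyl]-5-hydroxy-4H-chromen-4-one | O=c1cc(-c2ccc(OCc3ccccc3)cc2)oc2cc(OCc3ccccc3)cc(O)c12
F3 | step 4 | silyl triflate: 5-O-[diisopropyl(trifluoromethanesulfonyloxy)silyl] ether of F2 | O=c1cc(-c2ccc(OCc3ccccc3)cc2)oc2cc(OCc3ccccc3)cc(O[Si](C(C)C)(C(C)C)OS(=O)(=O)C(F)(F)F)c12
F4 | step 4 | silaketal, Si(iPr)2 bridging O3' of 2 and O5'' of F2, (2S) | O=C1C[C@@H](c2ccc(OC)c(O[Si](C(C)C)(C(C)C)Oc3cc(OCc4ccccc4)cc4oc(-c5ccc(OCc6ccccc6)cc5)cc(=O)c34)c2)Oc2cc(OCc3ccccc3)cc(O)c21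
F5 | step 4 | silepine: C2'–C6'' bonded, silicon-bridged, 7,7'',4'''-tri-O-benzyl, (2S) | O=C1C[C@@H](c2ccc(OC)c3O[Si](C(C)C)(C(C)C)Oc4c(c(OCc5ccccc5)cc5oc(-c6ccc(OCc7ccccc7)cc6)cc(=O)c45)-c23)Oc2cc(OCc3ccccc3)cc(O)c21
F6 | step 4 | biaryl: (2S)-7-(benzyloxy)-2-{2-[7-(benzyloxy)-2-[4-(benzyloxy)phenyl]-5-hydroxy-4-oxo-4H-chromen-6-yl]-3-hydroxy-4-methoxyphenyl}-5-hydroxychroman-4-one | O=C1C[C@@H](c2ccc(OC)c(O)c2-c2c(OCc3ccccc3)cc3oc(-c4ccc(OCc5ccccc5)cc4)cc(=O)c3c2O)Oc2cc(OCc3ccccc3)cc(O)c21
F7 | step 2 | chlorosilane: 5-O-[chloro(diisopropyl)silyl] ether of 3 | O=c1cc(-c2ccc(OC)cc2)oc2cc(OC)cc(O[Si](Cl)(C(C)C)C(C)C)c12
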